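The plan disconnects C3 of ring C, the single oxygen-bearing carbon lying between the aryl-bearing C2 (bound to O1) and the carbonyl carbon C4, as a one-carbon unit. In the key step dibromocarbene adds to the enol-ether double bond of a 2-aryl-3-silyloxybenzofuran and the resulting fused cyclopropane opens, so that the furan is expanded to the 4-pyranone ring C, both the C2–C3 and C3–C4 bonds are made, and a bromine is left at C3 as the handle for the methoxy group. The precursor is the tert-butyldimethylsilyl enol ether of a 2-(3-benzyloxy-4-methoxyphenyl)-6,7-dimethoxybenzofuran-3-one, assembled from 2,3-dimethoxyphenol and benzylated homoisovanillic acid.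

Key step: step 7

Remark: the target is achiral; every intermediate with a stereocentre (4, 6, 7, 8, 9, 12) is racemic and needs no stereocontrol, and ketone 9, which equilibrates with its enol, is handled under argon.

Step 1
Reactants: 1 (3-hydroxy-4-methoxyphenyl)acetic acid
Product: 2 benzyl [3-(benzyloxy)-4-methoxyphenyl]acetate
Conditions: BnBr, K2CO3, DMF, 60 °C
Reagents that add atoms: benzyl bromide, BrCc1ccccc1
Why: Williamson O-benzylation of the phenoxide and SN2 esterification of the carboxylate should run together under carbonate base, masking both acidic groups in one operation.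

Step 2
Reactants: 2 benzyl [3-(benzyloxy)-4-methoxyphenyl]acetate
Product: 4 benzyl 2-bromo-2-[3-(benzyloxy)-4-methoxyphenyl]acetate (racemic), via silyl ketene acetal 3 (not isolated)
Conditions: LiHMDS, TMSCl, THF, −78 °C; then NBS, −78 to 0 °C
Reagents that add atoms: N-bromosuccinimide, O=C1CCC(=O)N1Br; chlorotrimethylsilane, C[Si](C)(C)Cl (its atoms stay only in 3)
Why: Enolate α-halogenation: the ester enolate is trapped as silyl ketene acetal 3, which NBS should brominate far faster than the aromatic rings, while the ionic conditions spare the benzylic ether positions that a radical bromination would attack; the new stereocentre forms racemic.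

Step 3
Reactants: 4 benzyl 2-bromo-2-[3-(benzyloxy)-4-methoxyphenyl]acetate; 5 2,3-dimethoxyphenol
Product: 6 benzyl 2-[3-(benzyloxy)-4-methoxyphenyl]-2-(2,3-dimethoxyphenoxy)acetate (racemic)
Conditions: K2CO3, acetone, reflux
Reagents that add atoms: none
Why: Williamson ether synthesis, in which the phenoxide of 5 should displace the doubly activated benzylic α-bromide by SN2 to give the racemic aryloxy ester.

Step 4
Reactants: 6 benzyl 2-[3-(benzyloxy)-4-methoxyphenyl]-2-(2,3-dimethoxyphenoxy)acetate
Product: 7 2-[3-(benzyloxy)-4-methoxyphenyl]-2-(2,3-dimethoxyphenoxy)acetic acid (racemic)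
Conditions: LiOH·H2O, THF/MeOH/H2O, rt; then aq. HCl
Reagents that add atoms: lithium hydroxide, [Li+].[OH-]
Why: Saponification of the benzyl ester by acyl substitution with hydroxide should leave all aryl ethers untouched.

Step 5
Reactants: 7 2-[3-(benzyloxy)-4-methoxyphenyl]-2-(2,3-dimethoxyphenoxy)acetic acid
Product: 9 2-[3-(benzyloxy)-4-methoxyphenyl]-6,7-dimethoxy-1-benzofuran-3(2H)-one (racemic), via mixed trifluoroacetic anhydride 8 (not isolated)
Conditions: (CF3CO)2O, CH2Cl2, 0 °C to rt; aq. NaHCO3 work-up; argon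
Reagents that add atoms: trifluoroacetic anhydride, O=C(OC(=O)C(F)(F)F)C(F)(F)F (its atoms stay only in 8)
Why: Intramolecular Friedel–Crafts acylation through mixed anhydride 8, where the only free position ortho to the aryloxy oxygen is also para to a methoxy group, so closure to the five-membered ketone should be regiochemically unambiguous and needs no Lewis acid that would endanger the benzyl ether.

Step 6
Reactants: 9 2-[3-(benzyloxy)-4-methoxyphenyl]-6,7-dimethoxy-1-benzofuran-3(2H)-one
Product: 10 {2-[3-(benzyloxy)-4-methoxyphenyl]-6,7-dimethoxy-1-benzofuran-3-yl}oxy(tert-butyl)dimethylsilane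
Conditions: TBSOTf, Et3N, CH2Cl2, 0 °C, argon
Reagents that add atoms: tert-butyldimethylsilyl trifluoromethanesulfonate, CC(C)(C)[Si](C)(C)OS(=O)(=O)C(F)(F)F
Why: O-silylation of the enolisable ketone with a silyl triflate and amine base is driven by formation of the aromatic benzofuran, and the bulky silyl group is chosen so that the enol ether can be isolated and resists alkoxide attack at silicon in step 7.

Step 7
Reactants: 10 {2-[3-(benzyloxy)-4-methoxyphenyl]-6,7-dimethoxy-1-benzofuran-3-yl}oxy(tert-butyl)dimethylsilane; 11 bromoform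
Product: 14 2-[3-(benzyloxy)-4-methoxyphenyl]-3-bromo-7,8-dimethoxy-4H-chromen-4-one, via dibromocyclopropane 12 (not isolated), via siloxyflavylium bromide 13 (not isolated)
Conditions: KOtBu, CHBr3 (slow addition), toluene/hexane, −20 °C to rt
Reagents that add atoms: bromoform 11, BrC(Br)Br (the numbered reactant above)
Why: Proposed new method: dibromocarbene, formed by α-elimination from 11 with KOtBu, should add as an electrophile to the C2=C3 double bond of 10, the most electron-rich alkene in the molecule because both O1 and the silyloxy oxygen donate into it, to give the cis-fused dibromocyclopropane 12. In this strained bicycle the bromide syn to the five-membered ring should leave with concerted disrotatory opening of the cyclopropyl cation, which cleaves the former C2–C3 bond and gives the 3-bromo-4-silyloxyflavylium ion 13, stabilised by O1, the silyloxy group and the aryl ring. Removal of the silyl group from 13 by bromide or tert-butoxide then gives the 4-pyranone 14. Ring C is therefore closed not by a cyclisation but by one-carbon ring expansion of the furan through a two-electron electrocyclic opening of the fused cyclopropane, with the carbene carbon becoming C3 bonded to C2 and C4. The closest known reactions are the dihalocarbene ring expansion of cyclic silyl enol ethers to 2-halo enones and the Ciamician–Dennstedt carbon insertion into indoles and benzofurans. No stereocentre remains in 14, and the selectivity needed is chemoselectivity for the furan double bond over rings A and B and the benzyl ether, which the doubly oxygenated enol-ether character of C2=C3 secures.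

Step 8
Reactants: 14 2-[3-(benzyloxy)-4-methoxyphenyl]-3-bromo-7,8-dimethoxy-4H-chromen-4-one
Product: 15 2-[3-(benzyloxy)-4-methoxyphenyl]-3,7,8-trimethoxy-4H-chromen-4-one
Conditions: Pd2(dba)3 (cat.), tBuBrettPhos (cat.), Cs2CO3, MeOH, toluene, 80 °C
Reagents that add atoms: methanol, CO
Why: Palladium-catalysed C–O cross-coupling (Buchwald–Hartwig-type etherification), in which the C3–Br bond should add oxidatively to zerovalent palladium, bromide is exchanged for methoxide, and the bulky biarylphosphine drives C–O reductive elimination, with carbonate as a base mild enough to spare ring C.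

Step 9
Reactants: 15 2-[3-(benzyloxy)-4-methoxyphenyl]-3,7,8-trimethoxy-4H-chromen-4-one
Product: 16 diplotrin B, 2-(3-hydroxy-4-methoxyphenyl)-3,7,8-trimethoxy-4H-chromen-4-one
Conditions: H2 (1 atm), 10% Pd/C, EtOAc/MeOH, rt
Reagents that add atoms: none
Why: Catalytic hydrogenolysis of the benzyl aryl ether should free the 3'-phenol, while the methyl ethers and the tetrasubstituted C2=C3 bond of the chromone are not reduced under one atmosphere of hydrogen.

Compound list
1 | (3-hydroxy-4-methoxyphenyl)acetic acid (homoisovanillic acid) | COc1ccc(CC(=O)O)cc1O | starting material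
2 | benzyl [3-(benzyloxy)-4-methoxyphenyl]acetate | COc1ccc(CC(=O)OCc2ccccc2)cc1OCc1ccccc1 | intermediate
3 | {1-(benzyloxy)-2-[3-(benzyloxy)-4-methoxyphenyl]ethenyl}oxy(trimethyl)silane (silyl ketene acetal, E/Z mixture, not isolated) | COc1ccc(C=C(OCc2ccccc2)O[Si](C)(C)C)cc1OCc1ccccc1 | intermediate
4 | benzyl 2-bromo-2-[3-(benzyloxy)-4-methoxyphenyl]acetate (racemic) | COc1ccc(C(Br)C(=O)OCc2ccccc2)cc1OCc1ccccc1 | intermediate
5 | 2,3-dimethoxyphenol | COc1cccc(O)c1OC | starting material
6 | benzyl 2-[3-(benzyloxy)-4-methoxyphenyl]-2-(2,3-dimethoxyphenoxy)acetate (racemic) | COc1ccc(C(Oc2cccc(OC)c2OC)C(=O)OCc2ccccc2)cc1OCc1ccccc1 | intermediate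
7 | 2-[3-(benzyloxy)-4-methoxyphenyl]-2-(2,3-dimethoxyphenoxy)acetic acid (racemic) | COc1ccc(C(Oc2cccc(OC)c2OC)C(=O)O)cc1OCc1ccccc1 | intermediate
8 | 2-[3-(benzyloxy)-4-methoxyphenyl]-2-(2,3-dimethoxyphenoxy)acetic trifluoroacetic anhydride (racemic, not isolated) | COc1ccc(C(Oc2cccc(OC)c2OC)C(=O)OC(=O)C(F)(F)F)cc1OCc1ccccc1 | intermediate
9 | 2-[3-(benzyloxy)-4-methoxyphenyl]-6,7-dimethoxy-1-benzofuran-3(2H)-one (racemic) | COc1ccc(C2Oc3c(OC)c(OC)ccc3C2=O)cc1OCc1ccccc1 | intermediate
10 | {2-[3-(benzyloxy)-4-methoxyphenyl]-6,7-dimethoxy-1-benzofuran-3-yl}oxy(tert-butyl)dimethylsilane | COc1ccc2c(O[Si](C)(C)C(C)(C)C)c(-c3ccc(OC)c(OCc4ccccc4)c3)oc2c1OC | intermediate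
11 | bromoform | BrC(Br)Br | starting material
12 | 1a-[3-(benzyloxy)-4-methoxyphenyl]-1,1-dibromo-6b-[(tert-butyldimethylsilyl)oxy]-3,4-dimethoxy-1a,6b-dihydro-1H-cyclopropa[b][1]benzofuran (racemic, cis ring fusion, not isolated) | COc1ccc(C23Oc4c(OC)c(OC)ccc4C2(O[Si](C)(C)C(C)(C)C)C3(Br)Br)cc1OCc1ccccc1 | intermediate
13 | 2-[3-(benzyloxy)-4-methoxyphenyl]-3-bromo-4-[(tert-butyldimethylsilyl)oxy]-7,8-dimethoxychromenylium bromide (not isolated) | COc1ccc(-c2[o+]c3c(OC)c(OC)ccc3c(O[Si](C)(C)C(C)(C)C)c2Br)cc1OCc1ccccc1.[Br-] | intermediate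
14 | 2-[3-(benzyloxy)-4-methoxyphenyl]-3-bromo-7,8-dimethoxy-4H-chromen-4-one | COc1ccc(-c2oc3c(OC)c(OC)ccc3c(=O)c2Br)cc1OCc1ccccc1 | intermediate
15 | 2-[3-(benzyloxy)-4-methoxyphenyl]-3,7,8-trimethoxy-4H-chromen-4-one | COc1ccc(-c2oc3c(OC)c(OC)ccc3c(=O)c2OC)cc1OCc1ccccc1 | intermediate
16 | diplotrin B, 2-(3-hydroxy-4-methoxyphenyl)-3,7,8-trimethoxy-4H-chromen-4-one | COc1ccc(-c2oc3c(OC)c(OC)ccc3c(=O)c2OC)cc1O | target

Total step count: 9. Longest linear sequence: 9 steps (1 to 16); 5 and 11 are bought and enter at steps 3 and 7.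

Steps most likely to fail

Step 7 (labelled step). The carbene may fail to add to the hindered tetrasubstituted double bond. Alternatively, alkoxide may remove the silyl group from the cyclopropane before it ionises, so that the three-membered ring opens toward the dibromomethyl carbon without ring expansion. Excess base may also degrade ring C. The fallback uses only known flavone chemistry, sets out from 5 and comes back at 15. Phenol 5 is protected with MOMCl and iPr2NEt as 1,2-dimethoxy-3-(methoxymethoxy)benzene F1. Directed ortho-lithiation next to the acetal oxygen (n-BuLi, TMEDA, THF, 0 °C) and acylation with N,2-dimethoxy-N-methylacetamide should give 1-[3,4-dimethoxy-2-(methoxymethoxy)phenyl]-2-methoxyethan-1-one F2. Methanolic HCl should free 1-(2-hydroxy-3,4-dimethoxyphenyl)-2-methoxyethan-1-one F3. Acylation with 3-(benzyloxy)-4-methoxybenzoyl chloride in pyridine should give 2,3-dimethoxy-6-(methoxyacetyl)phenyl 3-(benzyloxy)-4-methoxybenzoate F4. Baker–Venkataraman rearrangement (KOtBu, THF) should give 1-[3-(benzyloxy)-4-methoxyphenyl]-3-(2-hydroxy-3,4-dimethoxyphenyl)-2-methoxypropane-1,3-dione F5, and cyclodehydration (cat. TsOH, toluene, 80 °C) should close ring C to 15, which continues with step 9.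

Step 8. β-Hydride elimination from the palladium methoxide may cause hydrodebromination, or methoxide may attack C2 and open ring C. The fallback reverses the polarity at C3, sets out from 14 and comes back at 15. Bromine–magnesium exchange (iPrMgCl·LiCl, THF, −40 °C) should give {2-[3-(benzyloxy)-4-methoxyphenyl]-7,8-dimethoxy-4-oxo-4H-chromen-3-yl}magnesium chloride F6. Trapping with B(OMe)3 should give dimethyl {2-[3-(benzyloxy)-4-methoxyphenyl]-7,8-dimethoxy-4-oxo-4H-chromen-3-yl}boronate F7. Oxidation in the same flask (H2O2, aq. NaOH, 0 °C) should give 2-[3-(benzyloxy)-4-methoxyphenyl]-3-hydroxy-7,8-dimethoxy-4H-chromen-4-one F8, and O-methylation (MeI, K2CO3, acetone) should give 15.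

Step 5. The acid medium may cleave the benzyl ether, the acylium ion may lose carbon monoxide to a stabilised benzylic oxocarbenium ion, or intermolecular acylation may compete. The fallback closes the ring by carbanion acylation instead of aromatic substitution, sets out from 4 and comes back at 9. Bromide 4 is used to alkylate commercial methyl 2-hydroxy-3,4-dimethoxybenzoate (K2CO3, DMF), giving methyl 2-{2-(benzyloxy)-1-[3-(benzyloxy)-4-methoxyphenyl]-2-oxoethoxy}-3,4-dimethoxybenzoate F9. Saponification of both esters (LiOH, aq. THF) should give 2-{[3-(benzyloxy)-4-methoxyphenyl](carboxy)methoxy}-3,4-dimethoxybenzoic acid F10. Heating with Ac2O and NaOAc should cause Perkin-type ring closure with decarboxylation to 2-[3-(benzyloxy)-4-methoxyphenyl]-6,7-dimethoxy-1-benzofuran-3-yl acetate F11. Mild methanolysis (K2CO3, MeOH, argon) should give 9.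

Further compounds
F1 | step 7 | 1,2-dimethoxy-3-(methoxymethoxy)benzene | COCOc1cccc(OC)c1OC
F2 | step 7 | 1-[3,4-dimethoxy-2-(methoxymethoxy)phenyl]-2-methoxyethan-1-one | COCOc1c(C(=O)COC)ccc(OC)c1OC
F3 | step 7 | 1-(2-hydroxy-3,4-dimethoxyphenyl)-2-methoxyethan-1-one | COCC(=O)c1ccc(OC)c(OC)c1O
F4 | step 7 | 2,3-dimethoxy-6-(methoxyacetyl)phenyl 3-(benzyloxy)-4-methoxybenzoate | COCC(=O)c1ccc(OC)c(OC)c1OC(=O)c1ccc(OC)c(OCc2ccccc2)c1
F5 | step 7 | 1-[3-(benzyloxy)-4-methoxyphenyl]-3-(2-hydroxy-3,4-dimethoxyphenyl)-2-methoxypropane-1,3-dione (racemic) | COC(C(=O)c1ccc(OC)c(OCc2ccccc2)c1)C(=O)c1ccc(OC)c(OC)c1O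
F6 | step 8 | {2-[3-(benzyloxy)-4-methoxyphenyl]-7,8-dimethoxy-4-oxo-4H-chromen-3-yl}magnesium chloride | COc1ccc(-c2oc3c(OC)c(OC)ccc3c(=O)c2[Mg]Cl)cc1OCc1ccccc1
F7 | step 8 | dimethyl {2-[3-(benzyloxy)-4-methoxyphenyl]-7,8-dimethoxy-4-oxo-4H-chromen-3-yl}boronate | COB(OC)c1c(-c2ccc(OC)c(OCc3ccccc3)c2)oc2c(OC)c(OC)ccc2c1=O
F8 | step 8 | 2-[3-(benzyloxy)-4-methoxyphenyl]-3-hydroxy-7,8-dimethoxy-4H-chromen-4-one | COc1ccc(-c2oc3c(OC)c(OC)ccc3c(=O)c2O)cc1OCc1ccccc1
F9 | step 5 | methyl 2-{2-(benzyloxy)-1-[3-(benzyloxy)-4-methoxyphenyl]-2-oxoethoxy}-3,4-dimethoxybenzoate (racemic) | COC(=O)c1ccc(OC)c(OC)c1OC(C(=O)OCc1ccccc1)c1ccc(OC)c(OCc2ccccc2)c1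
F10 | step 5 | 2-{[3-(benzyloxy)-4-methoxyphenyl](carboxy)methoxy}-3,4-dimethoxybenzoic acid (racemic) | COc1ccc(C(Oc2c(C(=O)O)ccc(OC)c2OC)C(=O)O)cc1OCc1ccccc1
F11 | step 5 | 2-[3-(benzyloxy)-4-methoxyphenyl]-6,7-dimethoxy-1-benzofuran-3-yl acetate | COc1ccc2c(OC(C)=O)c(-c3ccc(OC)c(OCc4ccccc4)c3)oc2c1OC
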